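**Retrosynthetic overview**
- Last step: the exocyclic C=CH2 comes from a ring enone C=O (Zn/Ti methylenation). Before that, the isovanillate C–O bond is made by Mitsunobu inversion of the (R)-configured ring alcohol.
- The only ring (11-membered) is formed in step 6 by closing the C1–C11 bond, the bond made when farnesyl diphosphate closes to the humulyl cation. H-atom transfer to the tail isoprene unit gives a tertiary C11 radical that adds to C1 of a terminal ynone; C1 stays sp2, as in γ-humulene.
- Open-chain ynone ⇐ ethyl ester (one-pot Weinreb/ethynyl Grignard) ⇐ (E)-vinyl iodide + zinc homoenolate (Negishi) ⇐ homopropargylic alcohol (Zr-catalysed carboalumination sets the 6E alkene).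
- Homopropargylic alcohol ⇐ (S)-epichlorohydrin as linchpin (isopropenyl Grignard/Cu, then acetylide). The single stereocentre comes from the chiral pool and is inverted at the end.

Assumption: positions are numbered as in farnesane/humulane biosynthesis (C1–C15); the commercial THF solutions of 2 and 8 count as starting materials.

**Step 1**
Reactants: 1 (S)-epichlorohydrin; 2 isopropenylmagnesium bromide
Product: 3 (S)-1-chloro-4-methylpent-4-en-2-ol
Conditions: CuI (10 mol %), THF, −40 to −20 °C; aqueous work-up
Reagents that add atoms: none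
Why: Cu-catalysed Grignard opening of the epoxide at its CH2 terminus (SN2) leaves the carbinol stereocentre (future C9) untouched and keeps the chloride for the second alkylation.

**Step 2**
Reactants: 3
Product: 5 (S)-6-methylhept-6-en-1-yn-4-ol, via (S)-epoxide 4 (not isolated)
Conditions: lithium acetylide–ethylenediamine complex (3 equiv), DMSO, 0 °C to rt; aqueous work-up
Reagents that add atoms: lithium acetylide ethylenediamine complex, [Li]C#C.NCCN
Why: The first equivalent of acetylide closes the chlorohydrin to the terminal epoxide (Williamson closure) and the second opens it at CH2 (SN2), so the stereocentre is again not involved.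

**Step 3**
Reactants: 5
Product: 7 (S,E)-1-iodo-2,6-dimethylhepta-1,6-dien-4-ol, via alkenylalane 6 (not isolated)
Conditions: Me3Al (3 equiv), Cp2ZrCl2 (25 mol %), CH2Cl2, 0 °C to rt; then I2, THF, −30 to 0 °C
Reagents that add atoms: trimethylaluminium, C[Al](C)C; iodine, II
Why: Negishi Zr-catalysed syn-carboalumination of the terminal alkyne (methyl to the internal carbon) and iodinolysis with retention fix the 6E trisubstituted alkene; the 1,1-disubstituted alkene is inert under these conditions.

**Step 4**
Reactants: 7; 8 (3-ethoxy-3-oxopropyl)zinc bromide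
Product: 9 ethyl (4E,7S)-7-hydroxy-5,9-dimethyldeca-4,9-dienoate
Conditions: Pd(OAc)2 (2 mol %), SPhos (4 mol %), 8 (2.5 equiv), THF, rt
Reagents that add atoms: none
Why: Negishi sp2–sp3 cross-coupling proceeds with retention of alkene geometry, and the zinc homoenolate tolerates the free hydroxyl and the ester.

**Step 5**
Reactants: 9
Product: 11 (6E,9S)-9-hydroxy-7,11-dimethyldodeca-6,11-dien-1-yn-3-one, via Weinreb amide 10 (not isolated)
Conditions: MeNH(OMe)·HCl (1.5 equiv), i-PrMgCl (4 equiv), THF, −20 °C; then HC≡CMgBr (4 equiv), 0 °C to rt; inverse quench into cold 1 M HCl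
Reagents that add atoms: ethynylmagnesium bromide, C#C[Mg]Br (the N(OMe)Me group of 10 comes from MeNH(OMe)·HCl, CNOC.Cl, and is lost again)
Why: One-pot Weinreb ketone synthesis from the ester: the chelated tetrahedral adduct stops over-addition, and the cold acidic quench keeps the liberated amine from adding to the ynone.

**Step 6**
Reactants: 11
Product: 13 (2E,6R,8E)-6-hydroxy-4,4,8-trimethylcycloundeca-2,8-dien-1-one, via (2Z)-enone 12 (not isolated)
Conditions: Fe(acac)3 (50 mol %), Ph(i-PrO)SiH2 (3 equiv), THF/i-PrOH 20:1, 40 °C, 11 added by syringe pump over 12 h (1 mM final); then I2 (5 mol %), CH2Cl2, rt, daylight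
Reagents that add atoms: none
Why: Proposed new method: Fe–H hydrogen-atom transfer to the 1,1-disubstituted alkene (faster than to the trisubstituted C6=C7 alkene or the electron-poor alkyne) gives the tertiary C11 radical, which closes 11-endo onto the unsubstituted ynone terminus C1 (polarity-matched, high dilution); the α-keto vinyl radical is reduced and protonated, and catalytic I2 equilibrates the kinetic 2Z enone to the 2E isomer, which lacks the allylic strain against the gem-dimethyl carbon; no stereocentre is formed and C9 is untouched; closest known chemistry is the Fe(acac)3/silane reductive olefin–acceptor coupling (HAT-initiated Giese reaction) and endo radical macrocyclisation onto enones.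

**Step 7**
Reactants: 13; 14 isovanillic acid (3-hydroxy-4-methoxybenzoic acid)
Product: 15 (1S,3E,8E)-3,10,10-trimethyl-7-oxocycloundeca-3,8-dien-1-yl 3-hydroxy-4-methoxybenzoate
Conditions: PPh3 (1.5 equiv), DIAD (1.5 equiv), 14 (1.5 equiv), THF, 0 °C to rt
Reagents that add atoms: none
Why: Mitsunobu esterification: SN2 displacement of the alkoxyphosphonium by the carboxylate inverts the carbinol centre (R to S), and the carboxylic acid (pKa about 4.5) reacts in preference to the phenol, so no protecting group is needed.

**Step 8**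
Reactants: 15
Product: 16 (1S,3E,8E)-3,10,10-trimethyl-7-methylidenecycloundeca-3,8-dien-1-yl 3-hydroxy-4-methoxybenzoate
Conditions: Zn, CH2Br2, TiCl4 (Lombardo reagent, excess), THF/CH2Cl2, 0 °C to rt
Reagents that add atoms: dibromomethane, BrCBr
Why: Lombardo–Takai methylenation: the non-basic Zn/Ti methylene reagent converts the enone C=O into the exocyclic methylene by 1,2-addition without touching the aryl ester, the phenol (held as its metal phenoxide) or the stereocentre.

**Compound list**
1 | (S)-epichlorohydrin, (S)-2-(chloromethyl)oxirane | ClC[C@@H]1CO1 | starting material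
2 | isopropenylmagnesium bromide | CC(=C)[Mg]Br | starting material
3 | (S)-1-chloro-4-methylpent-4-en-2-ol | ClC[C@@H](O)CC(C)=C | intermediate
4 | (S)-2-(2-methylprop-2-en-1-yl)oxirane | C=C(C)C[C@H]1CO1 | intermediate
5 | (S)-6-methylhept-6-en-1-yn-4-ol | C=C(C)C[C@H](O)CC#C | intermediate
6 | dimethylaluminium (S,E)-1-(dimethylalumanyl)-2,6-dimethylhepta-1,6-dien-4-olate | C=C(C)C[C@H](O[Al](C)C)C/C(C)=C/[Al](C)C | intermediate
7 | (S,E)-1-iodo-2,6-dimethylhepta-1,6-dien-4-ol | C=C(C)C[C@H](O)C/C(C)=C/I | intermediate
8 | (3-ethoxy-3-oxopropyl)zinc bromide | CCOC(=O)CC[Zn]Br | starting material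
9 | ethyl (4E,7S)-7-hydroxy-5,9-dimethyldeca-4,9-dienoate | C=C(C)C[C@H](O)C/C(C)=C/CCC(=O)OCC | intermediate
10 | (4E,7S)-7-hydroxy-N-methoxy-N,5,9-trimethyldeca-4,9-dienamide | C=C(C)C[C@H](O)C/C(C)=C/CCC(=O)N(C)OC | intermediate
11 | (6E,9S)-9-hydroxy-7,11-dimethyldodeca-6,11-dien-1-yn-3-one | C=C(C)C[C@H](O)C/C(C)=C/CCC(=O)C#C | intermediate
12 | (2Z,6R,8E)-6-hydroxy-4,4,8-trimethylcycloundeca-2,8-dien-1-one | O=C1/C=C\C(C)(C)C[C@H](O)C/C(C)=C/CC1 | intermediate
13 | (2E,6R,8E)-6-hydroxy-4,4,8-trimethylcycloundeca-2,8-dien-1-one | O=C1/C=C/C(C)(C)C[C@H](O)C/C(C)=C/CC1 | intermediate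
14 | isovanillic acid (3-hydroxy-4-methoxybenzoic acid) | COc1ccc(cc1O)C(=O)O | starting material
15 | (1S,3E,8E)-3,10,10-trimethyl-7-oxocycloundeca-3,8-dien-1-yl 3-hydroxy-4-methoxybenzoate | O=C1/C=C/C(C)(C)C[C@@H](OC(=O)c2ccc(OC)c(O)c2)C/C(C)=C/CC1 | intermediate
16 | (1S,3E,8E)-3,10,10-trimethyl-7-methylidenecycloundeca-3,8-dien-1-yl 3-hydroxy-4-methoxybenzoate | C=C1/C=C/C(C)(C)C[C@@H](OC(=O)c2ccc(OC)c(O)c2)C/C(C)=C/CC1 | target

**Totals**
Total step count: 8. Longest linear sequence: 8 (from 1).

**Three steps most likely to fail, with fallbacks**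

Step 6 (radical 11-ring closure). Threats are 6-endo attack of the C11 radical on C6=C7, simple reduction of the radical, transannular attack of the vinyl radical on C6=C7, and incomplete Z-to-E equilibration. The fallback sets out from 11 and returns at 13. Sodium p-toluenesulfinate and AcOH (EtOH, rt) add to the ynone to give (1E,6E,9S)-9-hydroxy-7,11-dimethyl-1-(4-methylbenzenesulfonyl)dodeca-1,6,11-trien-3-one F1. Under the same Fe–H conditions the C11 radical adds to the sulfonyl-bearing carbon of this doubly activated alkene and the α-keto radical expels the sulfonyl radical (addition–fragmentation, a radical vinylic substitution). This gives 13 directly as the E enone, through a more electrophilic acceptor and without a vinyl radical, a reduction step or an isomerisation stage.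

Step 7 (Mitsunobu on the ring alcohol). Threats are elimination towards the C6=C7 alkene, sluggish SN2 in the medium ring, and transannular oxa-Michael addition of the free hydroxyl of 13 to the enone. The fallback sets out from 9 and returns at 15, and moves the esterification ahead of the ring closure. Step 5 is stopped after its first stage and Weinreb amide 10 is isolated. Mitsunobu reaction of this open-chain alcohol with 14 gives (4R,6E)-10-[methoxy(methyl)amino]-2,6-dimethyl-10-oxodeca-1,6-dien-4-yl 3-hydroxy-4-methoxybenzoate F2. HC≡CMgBr (3.5 equiv, −20 to 0 °C) reacts at the Weinreb amide but not at the aryl ester with its phenoxide, and gives (4R,6E)-2,6-dimethyl-10-oxododeca-1,6-dien-11-yn-4-yl 3-hydroxy-4-methoxybenzoate F3. The Fe–H closure of step 6 then gives (1S,3E,8Z)-3,10,10-trimethyl-7-oxocycloundeca-3,8-dien-1-yl 3-hydroxy-4-methoxybenzoate F4, which is not isolated and is equilibrated by I2 to 15.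

Step 8 (methylenation beside an ester and a phenol). Threats are Lewis-acid damage to the diene and a sluggish reaction. The fallback sets out from 15 and returns at 16, using a two-step Peterson olefination. Me3SiCH2MgCl/CeCl3 (THF, −78 °C) adds 1,2 to the ketone to give (1S,3E,8E)-7-hydroxy-3,10,10-trimethyl-7-[(trimethylsilyl)methyl]cycloundeca-3,8-dien-1-yl 3-hydroxy-4-methoxybenzoate F5 (either C7 epimer). AcOH or silica then eliminates Me3SiOH through the β-silyl-stabilised ring allyl cation, which places the new double bond exocyclic only.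

**Further compounds**
F1 | step 6 | (1E,6E,9S)-9-hydroxy-7,11-dimethyl-1-(4-methylbenzenesulfonyl)dodeca-1,6,11-trien-3-one | C=C(C)C[C@H](O)C/C(C)=C/CCC(=O)/C=C/S(=O)(=O)c1ccc(C)cc1
F2 | step 7 | (4R,6E)-10-[methoxy(methyl)amino]-2,6-dimethyl-10-oxodeca-1,6-dien-4-yl 3-hydroxy-4-methoxybenzoate | C=C(C)C[C@@H](OC(=O)c1ccc(OC)c(O)c1)C/C(C)=C/CCC(=O)N(C)OC
F3 | step 7 | (4R,6E)-2,6-dimethyl-10-oxododeca-1,6-dien-11-yn-4-yl 3-hydroxy-4-methoxybenzoate | C=C(C)C[C@@H](OC(=O)c1ccc(OC)c(O)c1)C/C(C)=C/CCC(=O)C#C
F4 | step 7 | (1S,3E,8Z)-3,10,10-trimethyl-7-oxocycloundeca-3,8-dien-1-yl 3-hydroxy-4-methoxybenzoate | O=C1/C=C\C(C)(C)C[C@@H](OC(=O)c2ccc(OC)c(O)c2)C/C(C)=C/CC1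
F5 | step 8 | (1S,3E,8E)-7-hydroxy-3,10,10-trimethyl-7-[(trimethylsilyl)methyl]cycloundeca-3,8-dien-1-yl 3-hydroxy-4-methoxybenzoate | C[Si](C)(C)CC1(O)/C=C/C(C)(C)C[C@@H](OC(=O)c2ccc(OC)c(O)c2)C/C(C)=C/CC1
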